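**Plan**

Locants (diterpene numbering): ring A = C1–C5, C10 (C1 OAc, C4 Me2, C10 Me = C20); ring B = C5–C10 (C6 OH, C8=C9); bicyclo[3.2.1]octane with bridgeheads C11 and C13, keto bridge C15(=O)–C16(=C17H2), carbinol bridge C12 and third bridge C9=C8–C14H2.
Enabling feature: the five-membered ring C11–C15(=O)–C16–C13–C12(OH), with C9 on C11 trans to the C12 hydroxyl, is a trans-4-hydroxy-5-substituted cyclopentanone, the retron of a Piancatelli rearrangement; furan supplies C12, C13, C16, C15 and the ketone oxygen.
Cuts, in retrosynthetic order: C16=C17 (α-methylenation); C13–C14 (6-exo radical conjugate addition to the cyclopentenone); C11–C12 (4π electrocyclisation of a 2-furylcarbinol ester); C11–furan (aryllithium plus lactone); C9–C10 and C7–C8 (ester-tethered intramolecular Diels–Alder reaction).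
Forward order: ring A (from a cyclohexane-1,3-dione), then ring B together with the C1–O–C11 lactone, then the cyclopentenone, then ring C (which completes the bicycle), then the exocyclic methylene.
Stereochemistry: C1 from a Corey–Bakshi–Shibata reduction, relayed to quaternary C10 by the tether; C5 from hydroboration; C1 and C6 then reset by hydride delivery anti to the axial methyl groups; C11/C12 from conrotation under control of C10; C13 from the tether.

Key step: step 14

Remark: α denotes the face of the C10 methyl group (C20) and β the opposite face; 19 and 20 are carried as mixtures of C11 carbinol epimers because both ionise to the same cation in step 14, and 17 may sit partly as its cyclic hemiketal, which reacts through the open form.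

**Step 1**
Reactants: 1 4,4-dimethylcyclohexane-1,3-dione
Product: 2 2,4,4-trimethylcyclohexane-1,3-dione
Conditions: MeI, K2CO3, acetone, reflux
Reagents that add atoms: iodomethane CI
Why: Enolate C-alkylation of the acidic C2 position of a cyclic 1,3-dione is the standard route to 2-alkyl-1,3-diones.

**Step 2**
Reactants: 2 2,4,4-trimethylcyclohexane-1,3-dione
Product: 3 3-isobutoxy-2,6,6-trimethylcyclohex-2-en-1-one
Conditions: i-BuOH, TsOH·H2O (cat.), toluene, reflux, Dean–Stark
Reagents that add atoms: 2-methylpropan-1-ol CC(C)CO
Why: Acid-catalysed enol etherification (vinylogous ester formation) should occur at the carbonyl remote from the gem-dimethyl group for steric reasons, leaving the hindered carbonyl next to CMe2 as the ketone.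

**Step 3**
Reactants: 3 3-isobutoxy-2,6,6-trimethylcyclohex-2-en-1-one
Product: 5 2,4,4-trimethyl-3-vinylcyclohex-2-en-1-one, via tertiary magnesium alkoxide 4 (not isolated)
Conditions: CH2=CHMgBr, THF, 0 → 50 °C; then 1 M HCl, rt
Reagents that add atoms: vinylmagnesium bromide C=C[Mg]Br; water O
Why: Stork–Danheiser transposition, in which 1,2-addition of the Grignard reagent to the vinylogous ester followed by acidic hydrolysis and dehydration moves the carbonyl and gives the cross-conjugated dienone that holds C1–C7, C10 and the three methyl groups.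

**Step 4**
Reactants: 5 2,4,4-trimethyl-3-vinylcyclohex-2-en-1-one
Product: 6 (R)-2,4,4-trimethyl-3-vinylcyclohex-2-en-1-ol
Conditions: (S)-2-methyl-CBS-oxazaborolidine (20 mol %), catecholborane, toluene, −78 °C; then H2O
Reagents that add atoms: none
Why: Corey–Bakshi–Shibata reduction, in which the oxazaborolidine differentiates the fully substituted alkene arm from the CH2 arm of the enone and sets the C1 carbinol centre as (R), while catecholborane leaves the vinyl group untouched.

**Step 5**
Reactants: 7 prop-2-yn-1-ol
Product: 8 tert-butyldiphenyl(prop-2-yn-1-yloxy)silane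
Conditions: TBDPSCl, imidazole, CH2Cl2, 0 °C → rt
Reagents that add atoms: tert-butyl(chloro)diphenylsilane CC(C)(C)[Si](Cl)(c1ccccc1)c1ccccc1
Why: Silylation of a primary alcohol with a silyl chloride and imidazole gives a bulky, weakly nucleophilic ether on the future C14 oxygen that should survive until step 15.

**Step 6**
Reactants: 8 tert-butyldiphenyl(prop-2-yn-1-yloxy)silane
Product: 10 4-[(tert-butyldiphenylsilyl)oxy]but-2-ynoic acid, via lithium acetylide 9 (not isolated)
Conditions: n-BuLi, THF, −78 °C; CO2; then 1 M HCl
Reagents that add atoms: carbon dioxide O=C=O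
Why: Deprotonation of the terminal alkyne and carboxylation of the lithium acetylide installs the future C11.

**Step 7**
Reactants: 6 (R)-2,4,4-trimethyl-3-vinylcyclohex-2-en-1-ol; 10 4-[(tert-butyldiphenylsilyl)oxy]but-2-ynoic acid
Product: 11 (R)-2,4,4-trimethyl-3-vinylcyclohex-2-en-1-yl 4-[(tert-butyldiphenylsilyl)oxy]but-2-ynoate
Conditions: DCC, DMAP (cat.), CH2Cl2, −20 → 0 °C
Reagents that add atoms: none
Why: Steglich esterification at low temperature attaches the alkynoate dienophile to the diene through the C1 oxygen.

**Step 8**
Reactants: 11 (R)-2,4,4-trimethyl-3-vinylcyclohex-2-en-1-yl 4-[(tert-butyldiphenylsilyl)oxy]but-2-ynoate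
Product: 12 tricyclic dienyl lactone (γ-lactone C1–O–C11(=O)–C9; C5=C6 and C8=C9; C8–CH2OTBDPS; 1β-O; 10α-CH3)
Conditions: toluene (0.01 M), BHT (cat.), sealed tube, 160 °C
Reagents that add atoms: none
Why: Ester-tethered intramolecular Diels–Alder reaction of the 1-vinylcyclohexene diene with the alkynoate, in which the three-atom tether forces C9 onto the face of the C1 oxygen, so the C10 methyl ends up trans to that oxygen and the C1 chirality is relayed to quaternary C10.

**Step 9**
Reactants: 12 tricyclic dienyl lactone
Product: 14 hydroxy lactone (as 12 with C5–C6 saturated; 5β-H; 6β-OH), via C6 alkylborane 13 (not isolated)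
Conditions: BH3·THF, THF, 0 °C → rt; then 30% H2O2, pH 7 phosphate buffer, 0 °C → rt
Reagents that add atoms: hydrogen peroxide OO
Why: Hydroboration–oxidation of the electron-rich trisubstituted C5=C6 bond (the lactone-conjugated C8=C9 bond is deactivated) should place boron on C6 and hydrogen on C5 from the β face, away from the parallel C10 and C4 methyl groups, which sets the trans ring fusion.

**Step 10**
Reactants: 14 hydroxy lactone; 15 furan
Product: 17 furyl ketone diol (C9–C11(=O)–2-furyl; 1β-OH; 6β-OH; C8–CH2OTBDPS), via 2-furyllithium 16 (not isolated)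
Conditions: furan, n-BuLi, THF, 0 °C; then 14, −78 °C; then H2O
Reagents that add atoms: none
Why: Addition of an aryllithium to a lactone at low temperature should stop at the ketone stage because the tetrahedral lithium hemiketal persists until work-up, and it joins the four furan carbons to C11.

**Step 11**
Reactants: 17 furyl ketone diol
Product: 18 triketone (C1=O; C6=O; C11(=O)–2-furyl; 5β-H; 10α-CH3)
Conditions: Dess–Martin periodinane, CH2Cl2, rt
Reagents that add atoms: none
Why: Dess–Martin oxidation of both secondary alcohols under non-basic conditions erases the C1 and C6 carbinol configurations, which are opposite to those of the target, without epimerising C5.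

**Step 12**
Reactants: 18 triketone
Product: 19 triol (1α-OH equatorial; 6α-OH axial; C11 carbinol as epimer mixture)
Conditions: NaBH4, CeCl3·7H2O, MeOH, −40 → 0 °C
Reagents that add atoms: none
Why: Luche reduction should deliver hydride 1,2 to all three ketones, at C1 and C6 from the β face opposite to the axial C20 and C4 methyl groups (giving equatorial 1α-OH and axial 6α-OH), while the C11 carbinol forms as an inconsequential epimer mixture.

**Step 13**
Reactants: 19 triol
Product: 20 diacetate (1α-OAc; C11–OAc; free 6α-OH)
Conditions: Ac2O, DMAP (cat.), pyridine, 0 °C → rt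
Reagents that add atoms: acetic anhydride CC(=O)OC(C)=O
Why: DMAP-catalysed acetylation should esterify the C1 and C11 hydroxyls, whereas the axial C6 hydroxyl, syn-axial to two methyl groups, is too hindered to react under these conditions.

**Step 14**
Reactants: 20 diacetate
Product: 21 trans-4-hydroxy-5-substituted cyclopent-2-enone (C15=O; C16=C13; C12–OH; decalin attached through C9 to C11; 1α-OAc; 6α-OH; C8–CH2OTBDPS)
Conditions: Dy(OTf)3 (10 mol %), t-BuOH/H2O (5:1), 80 °C
Reagents that add atoms: water O
Why: Piancatelli rearrangement: Lewis acid ionises the furfuryl acetate at C11, water adds to furan C5 (the future C12), the hemiacetal opens to a 1-hydroxypentadienyl cation, and a 4π-conrotatory electrocyclisation forms the C11–C12 bond, after which proton loss leaves the C15 ketone (former furan oxygen) and the C13=C16 enone. The closest known reaction type is the acid-mediated rearrangement of 2-furylcarbinols to trans-4-hydroxy-5-substituted cyclopent-2-enones, an oxa-Nazarov-type process. The only ring closed is the cyclopentenone, by electrocyclic closure between the two termini (C11 and C12) of the pentadienyl cation. C11 and C12 are set together: the large groups (C9 on C11, OH on C12) sit on the outside of the U-shaped cation, so conrotation places them trans, and the sense relative to the decalin is expected from A(1,3) strain, which turns the dienyl plane perpendicular to the C8=C9 plane with the dienyl arm anti to the axial C20 methyl and closure on the C14 side, away from quaternary C10. The step needs ionisation only at C11 (secured by the furfuryl position, since the C1 acetate is not activated) and no leakage of the cation into the C8=C9 bond or onto a neighbouring oxygen (the orthogonal geometry prevents allylic delocalisation and the bulky silyl ether oxygen is a poor trap).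

**Step 15**
Reactants: 21 trans-4-hydroxy-5-substituted cyclopent-2-enone
Product: 22 triol (as 21 with free C14–OH)
Conditions: HF·pyridine, THF/pyridine, 0 °C → rt
Reagents that add atoms: none
Why: Fluoride-mediated silyl ether cleavage frees the primary allylic alcohol under conditions that should not touch the acetate or epimerise C11.

**Step 16**
Reactants: 22 triol
Product: 23 allylic bromide (C14–Br; C12–OH and C6–OH free)
Conditions: CBr4, PPh3, CH2Cl2, −20 °C
Reagents that add atoms: tetrabromomethane BrC(Br)(Br)Br
Why: Appel reaction, in which the unhindered primary allylic alcohol should be converted to the bromide faster than the hindered secondary C12 alcohol and the axial C6 alcohol.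

**Step 17**
Reactants: 23 allylic bromide
Product: 24 tetracyclic ketol (the target without C17; C15=O; C16H2; 12-OH syn to the keto bridge)
Conditions: Bu3SnH (syringe pump), AIBN (cat.), benzene (0.005 M), 80 °C
Reagents that add atoms: none
Why: Tin hydride-mediated 6-exo-trig radical conjugate addition (Giese type), in which the nucleophilic allylic radical bonds through C14 to the enone β-carbon C13 on the face cis to C9 and anti to the C12 hydroxyl (attack through C9 would give a four-membered ring), so C13 is set by the tether, ring C and the bicyclo[3.2.1]octane close together, and the α-keto radical at C16 is reduced.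

**Step 18**
Reactants: 24 tetracyclic ketol
Product: 26 target acetate (1α-OAc; 6α-OH; 12-OH; 16-methylene-15-ketone), via Mannich base 25 (not isolated)
Conditions: (CH2O)n, PhNHMe·CF3CO2H, THF, 65 °C
Reagents that add atoms: formaldehyde (as paraformaldehyde) C=O
Why: α-Methylenation by Mannich reaction with formaldehyde and the secondary ammonium salt followed by elimination of the amine, which can only occur at C16 because the other α-carbon, C11, is a bridgehead.

**Compound list**

1 | 4,4-dimethylcyclohexane-1,3-dione | O=C1CC(=O)C(C)(C)CC1 | starting material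
2 | 2,4,4-trimethylcyclohexane-1,3-dione | CC1C(=O)CCC(C)(C)C1=O | intermediate
3 | 3-isobutoxy-2,6,6-trimethylcyclohex-2-en-1-one | CC1=C(OCC(C)C)CCC(C)(C)C1=O | intermediate
4 | bromomagnesium 3-isobutoxy-2,6,6-trimethyl-1-vinylcyclohex-2-en-1-olate (racemic) | C=CC1(O[Mg]Br)C(C)=C(OCC(C)C)CCC1(C)C | intermediate (not isolated)
5 | 2,4,4-trimethyl-3-vinylcyclohex-2-en-1-one | C=CC1=C(C)C(=O)CCC1(C)C | intermediate
6 | (R)-2,4,4-trimethyl-3-vinylcyclohex-2-en-1-ol | C=CC1=C(C)[C@H](O)CCC1(C)C | intermediate
7 | prop-2-yn-1-ol | C#CCO | starting material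
8 | tert-butyldiphenyl(prop-2-yn-1-yloxy)silane | C#CCO[Si](c1ccccc1)(c1ccccc1)C(C)(C)C | intermediate
9 | lithium acetylide of 8 | [Li]C#CCO[Si](c1ccccc1)(c1ccccc1)C(C)(C)C | intermediate (not isolated)
10 | 4-[(tert-butyldiphenylsilyl)oxy]but-2-ynoic acid | OC(=O)C#CCO[Si](c1ccccc1)(c1ccccc1)C(C)(C)C | intermediate
11 | (R)-2,4,4-trimethyl-3-vinylcyclohex-2-en-1-yl 4-[(tert-butyldiphenylsilyl)oxy]but-2-ynoate | C=CC1=C(C)[C@H](OC(=O)C#CCO[Si](c2ccccc2)(c2ccccc2)C(C)(C)C)CCC1(C)C | intermediate
12 | tricyclic dienyl lactone: γ-lactone C1–O–C11(=O)–C9, C5=C6 and C8=C9 double bonds, C8–CH2OTBDPS, 1β-O, 10α-CH3 | O=C1O[C@@H]2CCC(C)(C)C3=CCC(CO[Si](c4ccccc4)(c4ccccc4)C(C)(C)C)=C1[C@]23C | intermediate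
13 | C6 alkylborane of 12 (5β-H, 6β-BH2) | O=C1O[C@@H]2CCC(C)(C)[C@H]3[C@H](B)CC(CO[Si](c4ccccc4)(c4ccccc4)C(C)(C)C)=C1[C@]23C | intermediate (not isolated)
14 | hydroxy lactone: as 12 with C5–C6 saturated, 5β-H, 6β-OH | O=C1O[C@@H]2CCC(C)(C)[C@H]3[C@H](O)CC(CO[Si](c4ccccc4)(c4ccccc4)C(C)(C)C)=C1[C@]23C | intermediate
15 | furan | c1ccoc1 | starting material
16 | 2-furyllithium | [Li]c1ccco1 | intermediate (not isolated)
17 | furyl ketone diol: C9–C11(=O)–2-furyl, 1β-OH, 6β-OH, 5β-H, C8–CH2OTBDPS | O=C(c1ccco1)C2=C(CO[Si](c3ccccc3)(c3ccccc3)C(C)(C)C)C[C@@H](O)[C@@H]4C(C)(C)CC[C@@H](O)[C@@]24C | intermediate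
18 | triketone: C1=O, C6=O, C11(=O)–2-furyl | O=C(c1ccco1)C2=C(CO[Si](c3ccccc3)(c3ccccc3)C(C)(C)C)CC(=O)[C@@H]4C(C)(C)CCC(=O)[C@@]24C | intermediate
19 | triol: 1α-OH (equatorial), 6α-OH (axial), C11 furyl carbinol as epimer mixture | OC(c1ccco1)C2=C(CO[Si](c3ccccc3)(c3ccccc3)C(C)(C)C)C[C@H](O)[C@@H]4C(C)(C)CC[C@H](O)[C@@]24C | intermediate
20 | diacetate: 1α-OAc, C11–OAc (epimer mixture), free 6α-OH | CC(=O)OC(c1ccco1)C2=C(CO[Si](c3ccccc3)(c3ccccc3)C(C)(C)C)C[C@H](O)[C@@H]4C(C)(C)CC[C@H](OC(C)=O)[C@@]24C | intermediate
21 | trans-4-hydroxy-5-substituted cyclopent-2-enone: C15=O, C16=C13, C12–OH trans to C9 on C11, C8–CH2OTBDPS | O=C1C=C[C@H](O)[C@H]1C2=C(CO[Si](c3ccccc3)(c3ccccc3)C(C)(C)C)C[C@H](O)[C@@H]4C(C)(C)CC[C@H](OC(C)=O)[C@@]24C | intermediate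
22 | triol: as 21 with free C14–OH | O=C1C=C[C@H](O)[C@H]1C2=C(CO)C[C@H](O)[C@@H]3C(C)(C)CC[C@H](OC(C)=O)[C@@]23C | intermediate
23 | allylic bromide: as 22 with C14–Br | O=C1C=C[C@H](O)[C@H]1C2=C(CBr)C[C@H](O)[C@@H]3C(C)(C)CC[C@H](OC(C)=O)[C@@]23C | intermediate
24 | tetracyclic ketol: the target without C17 | C1C(=O)[C@@H]2C3=C(C[C@H]1[C@@H]2O)C[C@H](O)[C@@H]1C(C)(C)CC[C@H](OC(C)=O)[C@@]31C | intermediate
25 | Mannich base: 24 with CH2N(CH3)Ph on C16 | CN(CC1C(=O)[C@@H]2C3=C(C[C@H]1[C@@H]2O)C[C@H](O)[C@@H]1C(C)(C)CC[C@H](OC(C)=O)[C@@]31C)c1ccccc1 | intermediate (not isolated)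
26 | CNP0149338.1: 1α-acetoxy-6α,12-dihydroxy-16-methylene-15-ketone | C=C1C(=O)[C@@H]2C3=C(C[C@H]1[C@@H]2O)C[C@H](O)[C@@H]1C(C)(C)CC[C@H](OC(C)=O)[C@@]31C | target

**Step count and risks**

Total steps: 18. Longest linear sequence: 16 steps (steps 1–4 and 7–18); steps 5 and 6 form the side branch.

Steps most likely to fail:

1. Step 14. The two senses of conrotation are told apart only by the decalin, so weak facial bias would give, beside 21, the trans isomer in which C11 and C12 are both inverted. Fallback (thermodynamic instead of kinetic control): it sets out from 24 obtained as a mixture and comes back at 24. The unwanted isomer is carried unseparated through steps 15–17 and ends as the facial isomer of the ketol F1. DBU (0.2 equiv) in toluene at 60 °C should open F1 by retro-aldol cleavage of C11–C12 to the seven-membered keto aldehyde F2, in which C13 epimerises through the aldehyde enol. Transannular aldol closure then returns the more stable 24: there the one-carbon bridge C12, which lies close to the plane of the C8=C9 bond, faces the C20 methyl, whereas in F1 the nearly perpendicular two-carbon keto bridge does.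

2. Step 17. The stabilised allylic radical may take hydrogen from the stannane before it cyclises, giving simple reduction at C14 or at C9 with alkene transposition. Fallback (polar instead of radical conjugate addition): it sets out from 23 and comes back at 24. PhSO2Na in DMF at rt should give the allylic sulfone F3. DBU in MeCN at 0 °C should then effect intramolecular Michael addition of the α-sulfonyl carbanion to C13 and give the sulfonyl ketol F4. Sodium amalgam (Na/Hg) with Na2HPO4 in MeOH at −20 °C removes the sulfone to give 24.

3. Step 10. The basic aryllithium may deprotonate the γ-positions (C7, C14) of the unsaturated lactone, or add a second time to the released ketone. Fallback (staged entry through the lactol): it sets out from 14 and comes back at 18. i-Bu2AlH in CH2Cl2 at −78 °C should give the lactol F5. Excess 2-furyllithium in THF at −78 → 0 °C adds to its open aldehyde form to give the furyl triol F6. Dess–Martin oxidation of all three carbinols, as in step 11, then gives 18.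

**Further compounds**

F1 | step 14 | facial isomer of ketol 24 (C11, C12 and C13 inverted) | C1C(=O)[C@H]2C3=C(C[C@@H]1[C@H]2O)C[C@H](O)[C@@H]1C(C)(C)CC[C@H](OC(C)=O)[C@@]31C
F2 | step 14 | seven-membered keto aldehyde (C15 ketone, C12 aldehyde on C13, C13 epimers) | O=CC1CC(=O)CC2=C(C1)C[C@H](O)[C@@H]3C(C)(C)CC[C@H](OC(C)=O)[C@@]23C
F3 | step 17 | allylic sulfone (23 with C14–SO2Ph) | O=C1C=C[C@H](O)[C@H]1C2=C(CS(=O)(=O)c3ccccc3)C[C@H](O)[C@@H]4C(C)(C)CC[C@H](OC(C)=O)[C@@]24C
F4 | step 17 | sulfonyl ketol (24 with SO2Ph on C14) | C1C(=O)[C@@H]2C3=C(C(S(=O)(=O)c4ccccc4)[C@H]1[C@@H]2O)C[C@H](O)[C@@H]1C(C)(C)CC[C@H](OC(C)=O)[C@@]31C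
F5 | step 10 | lactol (14 with C11 as hemiacetal) | OC1O[C@@H]2CCC(C)(C)[C@H]3[C@H](O)CC(CO[Si](c4ccccc4)(c4ccccc4)C(C)(C)C)=C1[C@]23C
F6 | step 10 | furyl triol (C11 furyl carbinol, 1β-OH, 6β-OH) | OC(c1ccco1)C2=C(CO[Si](c3ccccc3)(c3ccccc3)C(C)(C)C)C[C@@H](O)[C@@H]4C(C)(C)CC[C@@H](O)[C@@]24C
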